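Start from the leftover: while the two hands do not interconvert, what remains of each substrate counts the turnovers made on that hand, and the clock need not be read.

the same everywhere: left-handed substrate 0.061 M; right-handed substrate 0.061 M; solid reagent 0.152 M; impurity 0.30 mM
- Friday's: free catalyst 1.5 mM; racemization catalyst 0.12 mM; run made earlier
- Monday's: free catalyst 2.2 mM; racemization catalyst 0.12 mM; run made earlier
- Wednesday's: free catalyst 3 mM; racemization catalyst 0.24 mM; run made earlier
- flask: free catalyst 3.0 mM; racemization catalyst 0.12 mM; time 10 h

| run | time / h | left-handed product / % | right-handed product / % |
|---|---|---|---|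
| Friday's | 1.50 | 5.0 | 2.1 |
| Friday's | 3.00 | 12.4 | 6.0 |
| Friday's | 5.00 | 20.4 | 12.8 |
| Friday's | 6.00 | 24.9 | 16.4 |
| Friday's | 8.00 | 31.2 | 20.6 |
| Monday's | 1.50 | 7.3 | 3.7 |
| Monday's | 3.00 | 15.1 | 8.5 |
| Monday's | 5.00 | 25.9 | 17.6 |
| Monday's | 6.00 | 31.1 | 19.2 |
| Monday's | 8.00 | 37.2 | 26.0 |
| Wednesday's | 1.50 | 8.4 | 5.0 |
| Wednesday's | 3.00 | 18.9 | 11.4 |
| Wednesday's | 5.00 | 29.3 | 19.2 |
| Wednesday's | 6.00 | 35.0 | 23.0 |
| Wednesday's | 8.00 | 41.2 | 30.5 |

(readings scatter by 0.5 percentage points)

- excess of left-handed product over right-handed product in the product at 1.0 h
- excess of left-handed product over right-handed product in the product at 10 h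
- part of the left-handed substrate and right-handed substrate charged together that has reacted at 10 h

- free catalyst is single-handed; left-handed substrate and right-handed substrate are mirror images of each other, charged as a racemate, each of them at the stated concentration
- solid, in amounts per volume of the solution: solid reagent
- at the start none of the solid reagent is in solution
- an excess is the difference of the two amounts in percent of their sum
- an excess is below zero if the other one leads

Call a and b the parts of the left-handed and right-handed substrate left, each of its own charge. If each hand is consumed in proportion to what remains of it, under the same free catalyst, then ln a over ln b is the ratio of turnovers per unit of substrate, the selectivity factor s. Wednesday's readings at 8.00 h, counted as if no substrate changed hand, put a at 17.6 % and b at 39.0 %, so s reads 1.85.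

Object at once: Wednesday's run carried twice the racemization catalyst of Friday's run, and interconversion spoils the count. Friday's run differs in free catalyst as well, 1.5 mM against 3 mM, so the pair is no clean test; still, Friday's readings give s = 1.84, so keep s as a working figure.

At the start a and b stand near one, so the product excess is s minus one over s plus one, 29.7 %; take that for 1.0 h. Wednesday's first reading gives less, 25.4 %, but it rests on 13.4 % of product, read to 0.5 percentage points a reading, so it does not overturn the figure.

For the flask, borrow Wednesday's clock, since free catalyst and impurity match, though the flask has 0.12 mM of racemization catalyst against 0.24 mM. Let b fall from 8.00 h to 10 h by the factor it fell over the previous span: b = 28.2 %. Then a = b to the power s = 9.66 %, which gives 81.1 % reacted and an excess of 11.4 %. Might the solid stop the flask first? Its charge is 1.25 times the two substrates together, so at one per turnover its amount covers them, though this says nothing of how fast it dissolves.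

The forecast gives an excess of 30 % at 1.0 h, and 13.5 % with 79 % reacted at 10 h, a higher late excess and a lower conversion than mine, and says “racemization seems negligible”.

The flask gives an excess of 27.2 % at 1.0 h, and 12.0 % with 82.7 % reacted at 10 h. Its racemization catalyst stands at 0.109 % of its charge after 5.00 h. Apply s to the flask's end: 25 % of the right-handed substrate left gives a = 7.94 %, while the flask holds 9.3 % of the left-handed substrate, somewhat more.

    coupling partner + free catalyst + right-handed substrate → free catalyst + right-handed product (k = 2580 M⁻² h⁻¹)
    coupling partner + racemization catalyst → spent catalyst B (k = 93.9 M⁻¹ h⁻¹)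
    left-handed substrate + racemization catalyst ⇌ right-handed substrate + racemization catalyst, rate k3*[racemization catalyst]*[left-handed substrate] forward; the back reaction follows from the equilibrium constant (k = 5430 M⁻¹ h⁻¹)
    coupling partner + free catalyst + left-handed substrate → free catalyst + left-handed product (k = 4580 M⁻² h⁻¹)
    free catalyst + impurity → spent catalyst A (k = 1.12 × 10⁶ M⁻¹ h⁻¹)
    solid reagent ⇌ coupling partner, rate k6*(cs6 - [coupling partner]) while solid is left; crystals form when [coupling partner] > cs6 (solubility = 40.0 mM, k = 0.631 h⁻¹)

In the neighbour flask charged with 7.5 × 10⁻⁴ M of free catalyst, 72 % of the right-handed substrate left gives a = 54.5 % by s. The simulation of that flask leaves 56 % of the left-handed substrate, with 35.7 % reacted at an excess of 22.8 %.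

The data come from a simulation from invented constants, noise included.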